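**Substrate balance.** Substrate was conserved: what left the solid stood dissolved, as target, or as side product. So I read a percentage of target as an amount, [target] in mM, divided by the charge.

| flask | solid substrate | reagent | remark | time |
|---|---|---|---|---|
| autumn | 2.8 mM | 1.1 equiv | run made earlier |  |
| spring | 4.4 mM | 1.1 equiv | run made earlier |  |
| winter | 2 mM | 1.7 equiv | run made earlier |  |
| flask | 2.0 mM | 1.10 equiv |  | 4.0 min |

| run | time / min | target / % |
|---|---|---|
| autumn | 0.200 | 0.8 |
| autumn | 0.333 | 0 |
| autumn | 0.417 | 0.6 |
| autumn | 0.667 | 1.0 |
| autumn | 1.00 | 4.9 |
| autumn | 1.50 | 9.6 |
| autumn | 2.50 | 14.4 |
| spring | 0.333 | 1.5 |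
| spring | 0.667 | 3.7 |
| spring | 1.00 | 4.0 |
| spring | 1.33 | 5.8 |
| spring | 1.50 | 6.0 |
| spring | 2.00 | 10.2 |
| spring | 2.50 | 9.8 |
| winter | 0.200 | 1.2 |
| winter | 0.667 | 2.9 |
| winter | 1.00 | 8.7 |
| winter | 1.50 | 12.6 |
| winter | 2.50 | 19.2 |

(readings scatter by 1 percentage point)

- percentages count the solid substrate that a species holds: one side product counts as two
- solid, in amounts per volume of the solution: solid substrate
- the earlier runs were read with a standard deviation of 1 percentage point
- what may be going on: dissolved substrate + reagent -> target; 2 reagent -> self-condensation product; dissolved substrate + target -> side product; solid substrate <-> dissolved substrate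
- at the start none of the solid substrate is in solution

- south-west: doubling the amount of reagent, all else as stated
- north-east: doubling the solubility of the solid substrate, all else as stated
- south: doubling the dissolution coefficient of the solid substrate, all else as stated

* the target standing at 4.0 min, as a percentage of the solid substrate charged
* the change that raises the amount of target at 4.0 min, in percent of the solid substrate charged most ("none" if none brings more than 2 percentage points) (south-west / north-east / south / none)
* amount of target at 4.0 min, in percent of the solid substrate charged, after north-east

**Charge time.** In mM the last readings of autumn, spring and winter were 0.403 mM, 0.431 mM and 0.384 mM, though the charges ran from 2 mM to 4.4 mM. That looked like apparent zero order, with a mean flux of 0.162 mM min⁻¹. I defined the charge time as the charge divided by this flux, the time the flux needs to pass the whole charge; for the flask it was 12.3 min.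

**Main step.** The charge time was longer than the 4.0 min asked, so I expected solid to stand throughout, and for the main step I took time over charge time, 32.5 %.

**Self-condensation.** The flask held 2.20 mM of reagent, less than the smallest charge among the runs, autumn's 3.08 mM. Self-condensation spends reagent as well, so I scaled my figure in proportion to the reagent charge, a harsh step given spring's readings, and that left 23.2 %.

**Side product.** Autumn's last interval read 0.134 mM min⁻¹, below the mean flux. I took that rough reading as target lost to side product, which gave 19.2 %. Doubling the reagent gave the flask 4.40 mM, more than autumn's charge, so I chose south-west, and I left north-east near my figure.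

**The result.** The forecast stood above my figure, with 26 % (21 % to 31 %), north-east as best change and 43 % after north-east, on the ground that “Supply of dissolved substrate therefore limits the rate”. The flask gave 19.6 %, 20.3 % after north-east, and south-west as best change, with a gain of 4.3 percentage points.

    dissolved substrate + reagent → target (k = 18.0 M⁻¹ s⁻¹)
    2 reagent → self-condensation product (k = 2.90 M⁻¹ s⁻¹)
    dissolved substrate + target → side product (k = 13.0 M⁻¹ s⁻¹)
    solid substrate ⇌ dissolved substrate, rate k4*(cs4 - [dissolved substrate]) while solid is left; crystals form when [dissolved substrate] > cs4 (solubility = 0.640 mM, k = 0.00980 s⁻¹)

**Reagent's rates.** At 1.75 min the flask's reagent went 1.2 times as fast into self-condensation product as into target. At 4.00 min 13.2 % of its charge stood, beside 47.9 % of solid substrate. Time over charge time gave 16.3 % at 2.00 min, where the flask held 14.6 % of target. One more flask, charged with 0.50 mM, had by the same flux a reckoned charge time of 3.08 min, shorter than 4.0 min, and at 4.00 min its solid substrate stood at 0 %.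

(The numbers in the tables were generated by integration from invented constants; the scatter is artificial.)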